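**Retrosynthetic overview**

1. 13 ⇐ 12 (loss of three silyl groups) ⇐ lactone 7 + cyclobutane-1,3-dione 8. The cyclohexenetrione ring arises by 4 → 6 ring expansion of 8: lactone C3 and C2 are inserted into one C(=O)–CMe2 bond. The dihydrocoumarin ring (O1–C2–C3–C4–C4a–C8a) is a temporary tether, absent from the target, and is cleaved in the same operation.
2. Enabling feature: the strained, non-enolisable four-membered ring of 8 (two C=O, each flanked by two CMe2). After carbanion addition it fragments to a tertiary enolate whose carbon lies six atoms from the aryl-ester carbonyl C2 (a 3,5-dioxohexanoate array set up for Claisen closure).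
3. 7 ⇐ 6 (both phenols and the ketone silylated) ⇐ acylphloroglucinol 5 + ynal 2 by enantioselective carbene-catalysed annulation, which sets the only stereocentre (C4).
4. 5 ⇐ 3 + 4 (Friedel–Crafts acylation); 2 ⇐ 1 (formylation).
5. Ring order: aromatic ring bought; lactone ring (step 3, temporary); six-membered trione ring from the four-membered ring (step 5).

Key step: step 5

Assumption: the target is handled as the enol tautomer drawn; its stereocentre is R, which corresponds to 4S in the lactone intermediates because the CIP priorities change when C3 becomes part of the trione ring. The silyl enol ether is drawn Z; its geometry has no bearing on the route.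

**Route**

Step 1
Reactants: 1 4-phenylbut-1-yne
Product: 2 5-phenylpent-2-ynal
Conditions: n-BuLi, THF, −78 °C; DMF, −78 → 0 °C; inverse quench into cold 1 M HCl
Reagents that add atoms: N,N-dimethylformamide, CN(C)C=O
Why: Deprotonation of the terminal alkyne and formylation of the lithium acetylide with DMF (Bouveault-type formylation), the acidic inverse quench keeping dimethylamine from adding to the ynal; no stereocentre.

Step 2
Reactants: 3 2-methylbenzene-1,3,5-triol; 4 3-phenylpropanoyl chloride
Product: 5 1-(2,4,6-trihydroxy-3-methylphenyl)-3-phenylpropan-1-one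
Conditions: AlCl3 (3.5 equiv), PhNO2–CH2Cl2, 0 → 45 °C; 1 M HCl
Reagents that add atoms: none
Why: Friedel–Crafts C-acylation of the electron-rich phloroglucinol ring, whose two free positions are equivalent by symmetry and which is deactivated against a second acylation by the first acyl group; no stereocentre.

Step 3
Reactants: 5 1-(2,4,6-trihydroxy-3-methylphenyl)-3-phenylpropan-1-one; 2 5-phenylpent-2-ynal
Product: 6 (4S)-5,7-dihydroxy-8-methyl-4-(2-phenylethyl)-6-(3-phenylpropanoyl)-3,4-dihydro-2H-chromen-2-one
Conditions: chiral aminoindanol-derived N-mesityl triazolium chloride (10 mol%, the enantiomer that delivers 4S), PhMe–THF, 40 °C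
Reagents that add atoms: none
Why: Carbene-catalysed redox annulation of an ynal with a hydroxyarene (Coates–Claisen-type [3+3] annulation via the α,β-unsaturated acyl azolium): the C–C bond can form only at the single free ring carbon of 5, the chiral azolium shields one face of the β-carbon and so sets C4 as S, and lactonisation onto the neighbouring non-chelated OH releases the carbene; which flanking OH closes the lactone does not matter later, because step 5 opens this ring again.

Step 4
Reactants: 6 (4S)-5,7-dihydroxy-8-methyl-4-(2-phenylethyl)-6-(3-phenylpropanoyl)-3,4-dihydro-2H-chromen-2-one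
Product: 7 (4S)-5,7-bis[(tert-butyldimethylsilyl)oxy]-6-[(1Z)-1-[(tert-butyldimethylsilyl)oxy]-3-phenylprop-1-en-1-yl]-8-methyl-4-(2-phenylethyl)-3,4-dihydro-2H-chromen-2-one
Conditions: TBSOTf (3.5 equiv), Et3N (5 equiv), CH2Cl2, −78 → 23 °C; aq. NaHCO3
Reagents that add atoms: tert-butyldimethylsilyl trifluoromethanesulfonate, CC(C)(C)[Si](C)(C)OS(=O)(=O)C(F)(F)F
Why: Silyl triflate/amine silylation: both phenols are O-silylated and the aryl ketone is turned by soft enolisation into its silyl enol ether, which removes the only C–H acidity that would compete with C3 in step 5, while the aryl lactone enolises far more slowly under these conditions; C4 is untouched.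

Step 5
Reactants: 7 (4S)-tris-silylated lactone; 8 2,2,4,4-tetramethylcyclobutane-1,3-dione
Product: 12 2-[(1R)-1-{2,4-bis[(tert-butyldimethylsilyl)oxy]-3-[(1Z)-1-[(tert-butyldimethylsilyl)oxy]-3-phenylprop-1-en-1-yl]-6-hydroxy-5-methylphenyl}-3-phenylpropyl]-3-hydroxy-4,4,6,6-tetramethylcyclohex-2-ene-1,5-dione, via lithium lactone enolate 9 (not isolated), via lithium cyclobutanolate adduct 10 (not isolated), via ring-opened lithium enolate 11 (not isolated)
Conditions: LiHMDS (1.1 equiv), THF, −78 °C; 8 (1.1 equiv), −78 → −20 °C; LiHMDS (1.1 equiv), −20 → 23 °C; AcOH quench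
Reagents that add atoms: none
Why: Proposed new method: lithium enolate 9 (C3 of the lactone) adds to one carbonyl of 8 to give cyclobutanolate 10, the strained ring C(O)–CMe2 bond of which breaks (retro-aldol/retro-Claisen fragmentation) to the tertiary isopropyl-ketone enolate 11, and this enolate carbon attacks the lactone carbonyl C2 in a 6-exo-trig Claisen (Dieckmann) acyl substitution that expels the C8a phenoxide, so that the four ring carbons of 8 plus C3 and C2 end up as the six-membered trione ring (net insertion of C3–C2 into a ring C–C bond, with the lactone tether opened at the same time). The closest known reactions are the ring opening of 8 by alkoxides and amines to 2,2,4-trimethyl-3-oxopentanoyl derivatives (addition, then the same C–C fragmentation), the base-induced retro-aldol opening of 3-hydroxycyclobutanones, and the Claisen cyclisation of 3,5-dioxohexanoate esters to cyclohexane-1,3,5-triones. No new stereocentre is formed: C3 ends as the sp2 enol carbon, and C4, which bears no acidic hydrogen and no leaving group, keeps its configuration (the descriptor changes from S to R only through the change in CIP priorities). The step needs enolisation at C3 alone and C- rather than O-acylation in the closure: the first is secured by the silyl enol ether that masks the ketone, the silyl ethers on the phenols and the absence of α-hydrogens in 8, the second by the reversibility of O-acylation against the irreversible formation of the stabilised trione enolate. Reversal of the first addition is harmless because only the fragmentation is irreversible, and if internal proton transfer parks the intermediate as the β-keto-lactone enolate, the second charge of LiHMDS regenerates the distal enolate.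

Step 6
Reactants: 12 tris-silylated ring-expanded phenol
Product: 13 2-[(1R)-1-[2,4,6-trihydroxy-3-methyl-5-(3-phenylpropanoyl)phenyl]-3-phenylpropyl]-3-hydroxy-4,4,6,6-tetramethylcyclohex-2-ene-1,5-dione (CNP0236721.1)
Conditions: TBAF/AcOH (1:1, 4 equiv), THF, 0 → 23 °C
Reagents that add atoms: none
Why: Fluoride-mediated desilylation of the two aryl silyl ethers and of the silyl enol ether (which gives the ketone on protonation) under acetic-acid buffering, so that neither base-induced retro-Michael loss of configuration at the benzylic carbon nor acid-driven cyclodehydration to a xanthenone is expected; any silyl migration between oxygens during step 5 is erased here.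

**Compound list**

1 | 4-phenylbut-1-yne | C#CCCc1ccccc1 | starting material
2 | 5-phenylpent-2-ynal | O=CC#CCCc1ccccc1 | intermediate
3 | 2-methylbenzene-1,3,5-triol (2,4,6-trihydroxytoluene) | Cc1c(O)cc(O)cc1O | starting material
4 | 3-phenylpropanoyl chloride | O=C(Cl)CCc1ccccc1 | starting material
5 | 1-(2,4,6-trihydroxy-3-methylphenyl)-3-phenylpropan-1-one | Cc1c(O)cc(O)c(C(=O)CCc2ccccc2)c1O | intermediate
6 | (4S)-5,7-dihydroxy-8-methyl-4-(2-phenylethyl)-6-(3-phenylpropanoyl)-3,4-dihydro-2H-chromen-2-one | Cc1c(O)c(C(=O)CCc2ccccc2)c(O)c2c1OC(=O)C[C@@H]2CCc1ccccc1 | intermediate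
7 | (4S)-5,7-bis[(tert-butyldimethylsilyl)oxy]-6-[(1Z)-1-[(tert-butyldimethylsilyl)oxy]-3-phenylprop-1-en-1-yl]-8-methyl-4-(2-phenylethyl)-3,4-dihydro-2H-chromen-2-one | Cc1c(O[Si](C)(C)C(C)(C)C)c(/C(O[Si](C)(C)C(C)(C)C)=C/Cc2ccccc2)c(O[Si](C)(C)C(C)(C)C)c2c1OC(=O)C[C@@H]2CCc1ccccc1 | intermediate
8 | 2,2,4,4-tetramethylcyclobutane-1,3-dione | CC1(C)C(=O)C(C)(C)C1=O | starting material
9 | lithium enolate of 7 (lithium (4S)-4H-chromen-2-olate, deprotonated at C3) | Cc1c(O[Si](C)(C)C(C)(C)C)c(/C(O[Si](C)(C)C(C)(C)C)=C/Cc2ccccc2)c(O[Si](C)(C)C(C)(C)C)c2c1OC([O-])=C[C@@H]2CCc1ccccc1.[Li+] | intermediate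
10 | lithium 2,2,4,4-tetramethyl-3-oxo-1-[(4S)-lactone-3-yl]cyclobutan-1-olate (aldol adduct of 9 and 8; C3 configuration not defined, transient) | Cc1c(O[Si](C)(C)C(C)(C)C)c(/C(O[Si](C)(C)C(C)(C)C)=C/Cc2ccccc2)c(O[Si](C)(C)C(C)(C)C)c2c1OC(=O)C(C1([O-])C(C)(C)C(=O)C1(C)C)[C@@H]2CCc1ccccc1.[Li+] | intermediate
11 | lithium enolate (at the isopropyl ketone) of the (4S)-3-(2,2,4-trimethyl-3-oxopentanoyl) lactone (ring-opened; C3 configuration not defined, transient) | Cc1c(O[Si](C)(C)C(C)(C)C)c(/C(O[Si](C)(C)C(C)(C)C)=C/Cc2ccccc2)c(O[Si](C)(C)C(C)(C)C)c2c1OC(=O)C(C(=O)C(C)(C)C([O-])=C(C)C)[C@@H]2CCc1ccccc1.[Li+] | intermediate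
12 | 2-[(1R)-1-{2,4-bis[(tert-butyldimethylsilyl)oxy]-3-[(1Z)-1-[(tert-butyldimethylsilyl)oxy]-3-phenylprop-1-en-1-yl]-6-hydroxy-5-methylphenyl}-3-phenylpropyl]-3-hydroxy-4,4,6,6-tetramethylcyclohex-2-ene-1,5-dione | Cc1c(O[Si](C)(C)C(C)(C)C)c(/C(O[Si](C)(C)C(C)(C)C)=C/Cc2ccccc2)c(O[Si](C)(C)C(C)(C)C)c([C@@H](CCc2ccccc2)C2=C(O)C(C)(C)C(=O)C(C)(C)C2=O)c1O | intermediate
13 | 2-[(1R)-1-[2,4,6-trihydroxy-3-methyl-5-(3-phenylpropanoyl)phenyl]-3-phenylpropyl]-3-hydroxy-4,4,6,6-tetramethylcyclohex-2-ene-1,5-dione (CNP0236721.1) | Cc1c(O)c(C(=O)CCc2ccccc2)c(O)c([C@@H](CCc2ccccc2)C2=C(O)C(C)(C)C(=O)C(C)(C)C2=O)c1O | target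

**Step count and risks**

Total step count: 6. Longest linear sequence: 5 (3 → 5 → 6 → 7 → 12 → 13).

Steps most likely to fail:

1. Step 5 (Proposed new method). The addition of the hindered enolate to the carbonyl flanked by two quaternary carbons may be slow or revert. The cascade may also stop after fragmentation, when internal proton transfer leaves the stabilised β-keto-lactone enolate and the ring fails to close, or the liberated enolate may be trapped by remaining 8. The fallback uses known chemistry, sets out from 5 and rejoins the route at 13. Commercial syncarpic acid (2,2,4,4-tetramethylcyclohexane-1,3,5-trione) would be condensed with 3-phenylpropanal (L-proline cat., CH2Cl2, 23 °C; Knoevenagel condensation) to give 2-(3-phenylpropylidene)-4,4,6,6-tetramethylcyclohexane-1,3,5-trione F1, used in situ. Phloroglucinol 5 would then add through its one free ring carbon (Et3N or NaH, THF; Michael addition of Friedel–Crafts type) to give racemic 13 F2. Preparative SFC on a chiral stationary phase would deliver 13.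

2. Step 3. O-acylation of the phenols by the acyl azolium (redox esterification) may outrun C–C bond formation, or the strongly acidic triphenol may erode catalyst turnover and facial selectivity. The fallback sets out from 5 and rejoins the route at 6. Knoevenagel condensation of Meldrum's acid with 3-phenylpropanal would give 2,2-dimethyl-5-(3-phenylpropylidene)-1,3-dioxane-4,6-dione F3. Yb(OTf)3-catalysed Friedel–Crafts conjugate addition of 5 (MeNO2, 80 °C) would give the adduct 2,2-dimethyl-5-{3-phenyl-1-[2,4,6-trihydroxy-3-methyl-5-(3-phenylpropanoyl)phenyl]propyl}-1,3-dioxane-4,6-dione F4, not isolated, which lactonises with loss of acetone and carbon dioxide to the racemic lactone rac-6 F5. Resolution by preparative chiral SFC would give 6.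

3. Step 4. Silylation may stay incomplete at the two chelated, flanked phenols and at the crowded ketone, or the lactone may be silylated as well. The fallback sets out from 6 and rejoins the route at 13, bypassing 7, 12 and step 6 by transient protection. TMSOTf/Et3N in CH2Cl2 would give the tris(trimethylsilyl) analogue of 7 F6, freed from ammonium salt by pentane trituration and used crude. Under the conditions of step 5 with 8 it would pass through its lithium enolate F7, the lithium cyclobutanolate adduct F8 and the ring-opened lithium enolate F9 to the ring-expanded tris(trimethylsilyl) phenol F10, none of them isolated. Work-up with aqueous citric acid/MeOH would remove the three labile trimethylsilyl groups and give 13 directly.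

**Further compounds**

F1 | step 5 | 2-(3-phenylpropylidene)-4,4,6,6-tetramethylcyclohexane-1,3,5-trione | CC1(C)C(=O)C(=CCCc2ccccc2)C(=O)C(C)(C)C1=O
F2 | step 5 | racemic 13 | Cc1c(O)c(C(=O)CCc2ccccc2)c(O)c(C(CCc2ccccc2)C2=C(O)C(C)(C)C(=O)C(C)(C)C2=O)c1O
F3 | step 3 | 2,2-dimethyl-5-(3-phenylpropylidene)-1,3-dioxane-4,6-dione | CC1(C)OC(=O)C(=CCCc2ccccc2)C(=O)O1
F4 | step 3 | 2,2-dimethyl-5-{3-phenyl-1-[2,4,6-trihydroxy-3-methyl-5-(3-phenylpropanoyl)phenyl]propyl}-1,3-dioxane-4,6-dione (racemic) | Cc1c(O)c(C(=O)CCc2ccccc2)c(O)c(C(CCc2ccccc2)C2C(=O)OC(C)(C)OC2=O)c1O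
F5 | step 3 | racemic 6 | Cc1c(O)c(C(=O)CCc2ccccc2)c(O)c2c1OC(=O)CC2CCc1ccccc1
F6 | step 4 | (4S)-8-methyl-4-(2-phenylethyl)-5,7-bis[(trimethylsilyl)oxy]-6-[(1Z)-3-phenyl-1-[(trimethylsilyl)oxy]prop-1-en-1-yl]-3,4-dihydro-2H-chromen-2-one | Cc1c(O[Si](C)(C)C)c(/C(O[Si](C)(C)C)=C/Cc2ccccc2)c(O[Si](C)(C)C)c2c1OC(=O)C[C@@H]2CCc1ccccc1
F7 | step 4 | lithium enolate of F6 | Cc1c(O[Si](C)(C)C)c(/C(O[Si](C)(C)C)=C/Cc2ccccc2)c(O[Si](C)(C)C)c2c1OC([O-])=C[C@@H]2CCc1ccccc1.[Li+]
F8 | step 4 | lithium cyclobutanolate adduct of F7 and 8 | Cc1c(O[Si](C)(C)C)c(/C(O[Si](C)(C)C)=C/Cc2ccccc2)c(O[Si](C)(C)C)c2c1OC(=O)C(C1([O-])C(C)(C)C(=O)C1(C)C)[C@@H]2CCc1ccccc1.[Li+]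
F9 | step 4 | ring-opened lithium enolate from F8 | Cc1c(O[Si](C)(C)C)c(/C(O[Si](C)(C)C)=C/Cc2ccccc2)c(O[Si](C)(C)C)c2c1OC(=O)C(C(=O)C(C)(C)C([O-])=C(C)C)[C@@H]2CCc1ccccc1.[Li+]
F10 | step 4 | tris(trimethylsilyl) analogue of 12 | Cc1c(O[Si](C)(C)C)c(/C(O[Si](C)(C)C)=C/Cc2ccccc2)c(O[Si](C)(C)C)c([C@@H](CCc2ccccc2)C2=C(O)C(C)(C)C(=O)C(C)(C)C2=O)c1O
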